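Readings and results stem from a simulated flask from invented constants, noise included.

In a one-step world the rate is proportional to the catalyst and the apparent order in catalyst is exactly 1, so I take that as the zero of my scale and ask what pulls this flask below it.

| flask | substrate | gas | catalyst | remark |
|---|---|---|---|---|
| north | 2 M | 200 mM (held) | 2 mM | the very flask that is asked about, followed so far |
| flask | 2.0 M | 200 mM (held) | 2.0 mM |  |

north run (percent of the substrate charged)

| time / min | target / % | substrate / % |
|---|---|---|
| 12.0 | 41 | 58 |
| 25.0 | 75 | 29 |
| 40.0 | 95 | 8 |
| 50.0 | 96 | 1 |

(each reading ± 1.5 percentage points)

- the earlier runs were read with a standard deviation of 1.5 percentage points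
- at the start none of the gas is in solution
- no earlier run changes the charge of catalyst; that part of a forecast is a guess

1. apparent order in catalyst when 20% of the substrate are converted (percent change of the rate of making target for one percent more catalyst charged)

The flask is the north run followed on, but no run changes the catalyst, so my answer rests on a model. No gas is in solution at the start, so I let it enter at r = G(1 − c/c_sat), where r is the rate, c the dissolved gas and c_sat its saturation value. If reaction consumes gas in proportion to catalyst times c, the order in catalyst is c/c_sat, which is 1 − r/G. Taking 1/r = 1/G + a/S, with S the substrate and a a constant, the readings give 70.0 mM/min at mean S 1.58 M and 44.6 mM/min at 0.870 M. Read from these two rates, with their scatter, G comes to 231 mM/min, and I call it the gas ceiling, the rate of entry into a solution empty of gas. The early rate is lower than this ceiling, so in my model entry takes a part of the resistance and reaction the rest, and since the mean substrate of that first interval, 79.0% of the charge, lies close to the moment asked about, I commit to an order of 0.697.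

The forecast says 0.55, lower than my number, reasoning that if gas supply is partly limiting “the rate responds to catalyst about as it does to substrate”.

The flask gives 0.77, and at that conversion 80.4% of the catalyst stands as catalyst, the remainder as dormant form.

    substrate + partner + catalyst → target + catalyst, rate k1*[substrate]*[partner]*[catalyst]/(1 + ([substrate]/sat1)) (0.200 M, k = 2000 /M²/min)
    gas ⇌ partner, rate k2*(csat - [partner]) (kL = 1.20 /min)
    catalyst ⇌ dormant form (K = 16.0, k = 0.0410 /min)

The flask's rate at that conversion, 4.61 M/h, set against my ceiling gives a value of 1 − r/G lower than the flask's order, namely 0.667.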